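The earlier runs and the new flask stem from a simulated flask with constants of no real substance; noise was put on by code.

4 questions are put to this coupling: two orders at the birch charge, the starting material left in the larch run, and what the readings show.

| flask | starting material | coupling partner | free catalyst | time |
|---|---|---|---|---|
| birch | 80.0 mM | 64.0 mM | 2.40 mM |  |
| maple | 80.0 mM | 96.0 mM | 2.40 mM |  |
| ash | 80.0 mM | 64.0 mM | 3.60 mM |  |
| oak | 160 mM | 64.0 mM | 2.40 mM |  |
| larch | 32.0 mM | 16.0 mM | 2.40 mM | 17 min |

- birch run (time / min: [starting material] / mM): 2.1: 52.3; 4.2: 38.3; 6.4: 35.5; 8.5: 30.3; 11: 26.7; 13: 25.4; 15: 24.1; 17: 24.9
- maple run (time / min: [starting material] / mM): 2.1: 51.0; 4.2: 33.1; 6.4: 22.7; 8.5: 18.0; 11: 12.5; 13: 8.8; 15: 7.6; 17: 6.9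
- ash run (time / min: [starting material] / mM): 2.1: 43.8; 4.2: 31.5; 6.4: 28.5; 8.5: 25.0; 11: 21.4; 13: 19.6; 15: 19.2; 17: 16.7
- oak run (time / min: [starting material] / mM): 2.1: 123.4; 4.2: 113.9; 6.4: 108.6; 8.5: 107.0; 11: 104.3; 13: 102.4; 15: 101.6; 17: 99.5

(readings scatter by 1 mM)

- how the opening rate goes with [coupling partner] round the charge of the birch run: the exponent of the rate at two percent of starting material gone to product
- how the opening rate goes with [free catalyst] round the charge of the birch run: the exponent of the rate at two percent of starting material gone to product
- starting material in the larch run at 17 min, as a share of the starting material charged
- which of these the readings show (the two partners rest in a complex / nothing beyond the main steps / the by-product binds the second partner / the by-product ties up the catalyst)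

- Overall: starting material + coupling partner -> product, with free catalyst as catalyst.
- Constant volume, constant temperature.
- What is held in complexes is read along with the free species.
- "The second partner" is coupling partner.
- An order is taken over about fifteen percent of the charge, up and down.

Does the opening need the coupling partner? Take the opening constant k, the logarithm of charge over first reading, divided by the time of that reading: birch gives 0.202 min⁻¹. Against birch, k read in the maple run gives an exponent in coupling partner of 0.142, and k read in the ash run gives an exponent in catalyst of 0.860; both are readings with their scatter. So, on this reckoning, starting material goes onto the catalyst before the partner acts.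

Where does larch stop? In larch the coupling partner is the limiting reagent, which on a first count gives 50.0 % of the starting material left. Putting the opening back in, this reckoning lets the catalyst end as loaded catalyst, holding starting material without partner, so the stop line, the charge of starting material less the charges of partner and catalyst, falls at 13.6 mM, or 42.5 %.

Does larch reach it? Near 49.7 mM gone, the rate is 1.91 mM min⁻¹ in birch, 2.41 mM min⁻¹ in oak and 4.73 mM min⁻¹ in maple. Maple, which differs from birch in the partner charge, reads 2.48 times the birch rate, and oak, which differs in the charge of starting material, 1.26 times. This reckoning therefore takes the late rate to follow the partner, and answers that the by-product binds it. Larch, at its line, has turned 18.4 mM, less than birch had turned by its first reading, 27.7 mM. At k, read in the birch opening, the line takes 4.23 min; birch later runs slower than over its opening, but the 17 min allowed are 4.02 times as long, so this reckoning puts larch just above its line.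

The forecast gave 0.5, 1.1, 52 % and the by-product ties up the catalyst, with a higher partner exponent and a higher larch share than this reckoning: “That points to product holding catalyst.”

The flask gives 43.4 % in larch, with orders 0.14 and 0.99, and the answer: the by-product binds the second partner.

    free catalyst + starting material → loaded catalyst + by-product (103.8 L mol⁻¹ min⁻¹)
    loaded catalyst + coupling partner → product + free catalyst (990.0 L mol⁻¹ min⁻¹)
    coupling partner + by-product ⇌ reagent-by-product salt, settled at all times (579.0 L mol⁻¹)

That share is 13.9 mM, which is 0.297 mM above the stop line. The binding of partner into reagent-by-product salt moves the readings by 9.8 in units of the scatter, yet the larch share changes with it by less than a percentage point. In the ash run the same line falls at 12.4 mM, and the reading at 17 min is 16.7 mM, still 4.30 mM above it.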